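## Structural features

The target is a cembranoid with three rings: a 14-membered carbocycle (C1–C14), an α-methyl butenolide fused to it along C1–C2 (C1=C15, C16 carbonyl, ring oxygen on C2, C17 methyl) and a C7–C8 oxirane; C13 carries an acetate. The large ring holds two E trisubstituted olefins, C3=C4 (C18 methyl) and C11=C12 (C20 methyl). The oxirane (7S,8R, C19 methyl on C8) has C6 and C9 on the same side, so it is the epoxide of a Z C7=C8 olefin. Only C7 and C8 are neighbouring stereocentres. C2 (R) and C13 (R) are separated by the sp2 carbon C1 and the C14 methylene, so no centre can be relayed from another and each must be set on its own. The fragile points are four: the C2 hydrogen (γ-hydrogen of the butenolide and allylic to C3=C4, easily removed by base), the allylic C13 acetate (ionised by zerovalent palladium, and a β-leaving group once C1 is a ketone), the acid-labile trisubstituted oxirane, and the isomerisable Z olefin. The real difficulty is to close the 14-membered ring without exposing lactone, acetate or oxirane to the closing conditions, while fixing three trisubstituted olefin geometries (one Z) and the remote centres C2, C13 and C7/C8. The key step exploits C10: it is a plain methylene bonded to the vinylic C11 of the E C11=C12 olefin, on the side of the ring far from the lactone. With the oxirane carried as the Z C7=C8 olefin, a vinyl extension C9=C10 gives a diene whose terminal carbon becomes a C10 borane that can be joined to a C11 iodide.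

## Logic of the disconnections

38 to 37: the two C–O bonds of the oxirane (C7–O, C8–O) are cut. The epoxide is the most acid-sensitive group and its cis geometry is fully encoded in a Z olefin, so it is put in last. This removes one ring and two stereocentres. The forward step must transfer oxygen syn, to the most electron-rich of four C=C bonds, on the face that gives 7S,8R.

37 to 36 to 35: the C13 O–acyl bond is cut and the acetate is exchanged for a silyl ether. An allylic acetate would not survive zerovalent palladium or the basic steps before it. The demand is a desilylation that does not epimerise C2.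

35 to 34 to 33 to 31 + 32, and 31 to 30: the butenolide is cut at C1=C15 (intramolecular phosphonate olefination) and at O–C16 (ester). The lactone is built after the ring closure because its C2 hydrogen is base-labile. This reduces the lactone to a C2 carbinol, a masked C1 ketone and a three-carbon acid. The forward steps need a ketal hydrolysis that spares the silyl ether and an olefination run with a weak base.

30 to 28 (through 29): C10–C11 is cut. It joins an sp3 methylene to an sp2 carbon whose geometry can be fixed beforehand, and it lies far from C1/C2. The macrocycle becomes an acyclic chain with all three olefin geometries already in place. The forward step needs hydroboration at one of five C=C bonds only, a stereoretentive coupling and high dilution.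

28 to 27 to 26 to 24 + 4: after unmasking C1 and C13, the C13–C14 bond is cut as an aldol. The 1,3-relationship of O13 and O1 is the aldol retron, and the cut is convergent: it delivers the C11–C13 unit with its iodide, E geometry and C20 methyl ready-made. The forward step must enolise the methyl side of 24 only and control the new C13 centre by the reagent.

4 to 3 to 1: the C12–C20 bond and the C11–I bond are cut back to an alkyne. Syn carbometalation of a three-carbon alkynol fixes the E geometry on the smallest possible substrate.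

24 to 23 to 22 to 21 to 20 to 19 to 18: the C1–C14 bond is cut (methyl addition to an aldehyde) and the two oxygens on C1/C2 are traced back to one acetonide. The demand is to tell the two oxygens apart, which a p-methoxybenzylidene acetal opened at the less hindered oxygen achieves, and to keep the α-alkoxy β,γ-unsaturated carbonyl compounds 22 and 24 configurationally intact.

18 to 16 + 17, and 16 to 11 + 12: C8–C9 is cut as an sp2–sp2 coupling and C7=C8 as a Wittig olefination. A Z trisubstituted diene is most safely reached from an aldehyde through a Z iodoalkene and a stereoretentive vinylation. The demand is Z selectivity in the olefination.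

11 to 10 to 7 + 8, and 7 to 5 + 6: C5–C6 is cut as a [3,3] shift and C3–C4 as a Grignard addition. One rearrangement sets the E C3=C4 olefin and adds the two-carbon arm C6–C7 at the ester level, while 5 supplies C2 from the chiral pool. The demands are a chair transition state for E selectivity and no epimerisation of 5.

## Other disconnections considered

Alternative 1: the cut is C13–C14, with the butenolide olefin returned to an exocyclic C1=C14 methylene, which leads to the open-chain trienal lactone A1.
- Forward step: Me2AlCl activates the C13 aldehyde of A1, the C14 methylene attacks C13 and H15 passes to the aldehyde oxygen in a six-membered ene transition state. One step would close the 14-membered ring, make the C13 carbinol and move the olefin into C1=C15, giving A2.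
- In its favour: bond economy at the ring closure is better than in the chosen plan. No protecting group at C13, no separate lactone olefination and no transition metal are needed, and only acetylation and epoxidation would remain.
- Against it here: C13 would be controlled only by the conformation of a macrocyclic transition state, with C2 four atoms away across the lactone. The Lewis acid also meets two trisubstituted olefins that are competent ene and cation–olefin partners, and the β-methylene lactone can isomerise to the butenolide before it has acted as ene donor.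
- A structural flaw: A2 carries a 7E olefin, and syn epoxidation of an E olefin can only give the trans epoxide. The (7S,8R) oxirane of the target needs the Z chain, so the chain would have to be remade.
- Comparison: on step economy after ring closure this plan is better (two steps against seven). On convergency the two are equal. On control of C13 the chosen plan is stronger (reagent control on an acyclic ketone). Mechanistically the chosen plan keeps the base-labile lactone out of the ring closure, whereas here it is exposed to a Lewis acid, a different risk and not clearly a smaller one.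

Alternative 2: the cut is C1–C2, made forwards by a [2,3]-Wittig shift that also breaks O–C16 of the 17-membered propargyl allyl ether A3.
- Forward step: a chiral lithium amide removes a propargylic C2 proton of A3, the carbanion adds to C1 through a five-membered envelope, and the ring contracts from 17 to 14 members. The product A4 has a C2 propargylic hydroxyl and a C1 isopropenyl group.
- In its favour: the macrocyclisation becomes an easy etherification, and the C–C bond is formed by a contraction that needs no high dilution. On this point the plan is the equal or the better of a palladium coupling at high dilution. The C2 hydroxyl of A4 could later direct hydrometalation of C3≡C4 to place the C18 methyl with E geometry.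
- Against it here: A4 has a stereocentre at C1 that the target, with sp2 C1, does not keep, so the diastereocontrol of the shift is spent on a centre that is destroyed. The absolute configuration at C2 would depend on an enantioselective deprotonation next to the existing C13 and oxirane centres, which may be matched or mismatched. The oxirane is exposed to a strong amide base, which can isomerise epoxides to allylic alcohols.
- After the key step the alkyne must become the methylated E olefin, the isopropenyl group must be oxidised to the C16 acid level, the olefin moved to C1=C15 and the lactone closed, then silyl exchanged for acetate.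
- Comparison: ring formation is equal or better here. Structure and step economy favour the chosen plan, which carries C1 as a masked ketone, needs no olefin migration and reaches the target in seven steps after ring closure.

Alternative 3: the cut is at C11=C12, taken back to a C11≡C12 triple bond and opened by alkyne metathesis to the methyl-capped diyne A5.
- Forward step: (4-MeOC6H4)C≡Mo(OSiPh3)3 exchanges the two alkynes of A5 through metallacyclobutadienes, a volatile C4 alkyne is lost and the cycloalkyne A6 forms. After desilylation of A6, the C13 hydroxyl would direct a ruthenium-catalysed trans-hydrostannation (tin on C12), and methyl-for-tin exchange would install C20 with E geometry.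
- In its favour: the catalyst ignores every C=C bond and tolerates the butenolide, so the ring can be closed with lactone and oxirane in place. The oxirane can then be set by a reagent on an acyclic Z olefin, which is more predictable than epoxidation of a macrocycle; on this point the plan is better than the chosen one. Reliability of ring closure and the need for dilution are equal.
- Against it here: the base-labile C2 and the acid-labile oxirane must survive the whole fragment assembly, the tin hydride step and the methylation with its Lewis acidic tin and copper salts. Four operations follow ring closure only to reach the C11=C12/C20/C13-acetate array that the chosen plan brings in ready-made with 4. The propargylic silyl ether next to one reacting alkyne slows the metathesis, and tin is used stoichiometrically.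
- Comparison: functional-group orthogonality and epoxide control favour this plan. The chosen plan needs no stereochemical operation at C11=C12 after ring closure and keeps the sensitive lactone and oxirane for the last steps.

Key step: step 17

Remarks before the steps:
- Cembranoid numbering (C1–C20) is used for positions throughout.
- Structures 28 and 30 were checked atom by atom against the target. C2 R, C13 R, 3E, 7Z and 11E map onto it unchanged (7Z is the geometry that leads to the cis 7S,8R oxirane), so neither structure needs correction.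
- The design changes lie in the route to 28. The iodoalkene with its E geometry and C20 methyl is made on a three-carbon unit (4) instead of by carbometalation of a late, ketal-bearing intermediate. C13 is set by a chiral boron reagent.
- Assumption: (−)-Ipc2BCl directs the methyl-ketone enolate to the Re face of the aldehyde, as in known reagent-controlled methyl-ketone aldol reactions; this sense is taken from recollection of that chemistry and is not derived here, and the influence of the C2 centre is unknown.
- Assumption: the L-fructose-derived ketone of step 24 is prepared from L-sorbose by the known route.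

## Route

Step 1
Reactants: 1 prop-2-yn-1-ol
Product: 3 (E)-3-iodo-2-methylprop-2-en-1-ol, via alkenylalane 2 (not isolated)
Conditions: Me3Al, Cp2ZrCl2 (0.25 equiv), CH2Cl2, 0 °C → rt; then I2, THF, −30 → 0 °C; aq. Na2S2O3/NaHCO3
Reagents that add atoms: trimethylaluminium, C[Al](C)C; iodine, II
Why: Negishi zirconium-catalysed methylalumination adds methyl and aluminium syn across the alkyne (methyl to the internal carbon), and iodinolysis with retention gives the E iodoalkene with the C20 methyl; the hydroxyl is carried as its aluminium alkoxide.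

Step 2
Reactants: 3 (E)-3-iodo-2-methylprop-2-en-1-ol
Product: 4 (E)-3-iodo-2-methylprop-2-enal
Conditions: MnO2, CH2Cl2, rt
Reagents that add atoms: none
Why: Allylic oxidation with MnO2 stops at the aldehyde and leaves the olefin geometry untouched; the volatile enal is used as a dried solution.

Step 3
Reactants: 5 (S)-2,2-dimethyl-1,3-dioxolane-4-carbaldehyde; 6 isopropenylmagnesium bromide
Product: 7 1-[(4S)-2,2-dimethyl-1,3-dioxolan-4-yl]-2-methylprop-2-en-1-ol (both carbinol epimers)
Conditions: THF, −78 → 0 °C
Reagents that add atoms: none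
Why: Grignard 1,2-addition forms C3–C4; the new carbinol carbon (future C3) becomes sp2 in the next step, so its configuration is irrelevant, and the low temperature protects the C2 centre of the α-alkoxy aldehyde.

Step 4
Reactants: 7 1-[(4S)-2,2-dimethyl-1,3-dioxolan-4-yl]-2-methylprop-2-en-1-ol; 8 triethyl orthoacetate
Product: 10 ethyl (4E)-5-[(4R)-2,2-dimethyl-1,3-dioxolan-4-yl]-4-methylpent-4-enoate, via ketene acetal 9 (not isolated)
Conditions: EtCO2H (cat.), neat 8, 140 °C, EtOH distilled off
Reagents that add atoms: none
Why: Johnson–Claisen rearrangement; the chair transition state with the dioxolanyl group equatorial gives the E C3=C4 olefin from both carbinol epimers and forms C5–C6, while C2 is not involved (its descriptor changes only through the priority rules).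

Step 5
Reactants: 10 ethyl (4E)-5-[(4R)-2,2-dimethyl-1,3-dioxolan-4-yl]-4-methylpent-4-enoate
Product: 11 (4E)-5-[(4R)-2,2-dimethyl-1,3-dioxolan-4-yl]-4-methylpent-4-enal
Conditions: i-Bu2AlH (1.05 equiv), CH2Cl2, −78 °C; Rochelle salt
Reagents that add atoms: none
Why: Partial ester reduction; the tetrahedral aluminium hemiacetal is stable at −78 °C and releases the C7 aldehyde only on work-up.

Step 6
Reactants: 11 (4E)-5-[(4R)-2,2-dimethyl-1,3-dioxolan-4-yl]-4-methylpent-4-enal; 12 ethyltriphenylphosphonium iodide
Product: 16 (4R)-4-[(1E,5Z)-6-iodo-2-methylhepta-1,5-dien-1-yl]-2,2-dimethyl-1,3-dioxolane, via ethylidenetriphenylphosphorane 13 (not isolated), via (1-iodoethyl)triphenylphosphonium iodide 14 (not isolated), via (1-iodoethylidene)triphenylphosphorane 15 (not isolated)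
Conditions: 12, n-BuLi, THF, 0 °C → rt; I2, −78 °C; NaN(SiMe3)2, −20 °C; then 11, −78 → −20 °C
Reagents that add atoms: iodine, II
Why: Stork–Zhao-type Wittig olefination with the α-iodo ylide; the kinetically formed cis oxaphosphetane of this non-stabilised ylide places iodine cis to the chain, which fixes the Z geometry of C7=C8 and brings in C19.

Step 7
Reactants: 16 (4R)-4-[(1E,5Z)-6-iodo-2-methylhepta-1,5-dien-1-yl]-2,2-dimethyl-1,3-dioxolane; 17 4,4,5,5-tetramethyl-2-vinyl-1,3,2-dioxaborolane
Product: 18 (4R)-4-[(1E,5Z)-2,6-dimethylocta-1,5,7-trien-1-yl]-2,2-dimethyl-1,3-dioxolane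
Conditions: PdCl2(dppf)·CH2Cl2 (5 mol%), aq. K3PO4, THF, 50 °C
Reagents that add atoms: none
Why: Suzuki–Miyaura alkenyl–alkenyl coupling proceeds with retention at the iodoalkene, so the vinyl group (C9=C10) ends cis to C6 and the Z diene is obtained.

Step 8
Reactants: 18 (4R)-4-[(1E,5Z)-2,6-dimethylocta-1,5,7-trien-1-yl]-2,2-dimethyl-1,3-dioxolane
Product: 19 (2R,3E,7Z)-4,8-dimethyldeca-3,7,9-triene-1,2-diol
Conditions: AcOH/THF/H2O (3:1:1), 40 °C
Reagents that add atoms: none
Why: Mild hydrolysis of a terminal acetonide; the weak acid avoids ionisation of the allylic C2–O bond and protonation of the diene.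

Step 9
Reactants: 19 (2R,3E,7Z)-4,8-dimethyldeca-3,7,9-triene-1,2-diol
Product: 20 (4R)-4-[(1E,5Z)-2,6-dimethylocta-1,5,7-trien-1-yl]-2-(4-methoxyphenyl)-1,3-dioxolane (both acetal epimers)
Conditions: 4-MeOC6H4CH(OMe)2, pyridinium p-toluenesulfonate (cat.), CH2Cl2, rt
Reagents that add atoms: 4-methoxybenzaldehyde dimethyl acetal, COc1ccc(cc1)C(OC)OC
Why: Acid-catalysed transacetalisation of the 1,2-diol, which prepares the regioselective placement of the p-methoxybenzyl group.

Step 10
Reactants: 20 (4R)-4-[(1E,5Z)-2,6-dimethylocta-1,5,7-trien-1-yl]-2-(4-methoxyphenyl)-1,3-dioxolane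
Product: 21 (2R,3E,7Z)-2-[(4-methoxyphenyl)methoxy]-4,8-dimethyldeca-3,7,9-trien-1-ol
Conditions: i-Bu2AlH (3 equiv), CH2Cl2, −78 → 0 °C
Reagents that add atoms: none
Why: Reductive acetal opening; the aluminium reagent coordinates the less hindered primary oxygen and cleaves that C–O bond, leaving the p-methoxybenzyl ether on the secondary C2 oxygen and a free C1 alcohol.

Step 11
Reactants: 21 (2R,3E,7Z)-2-[(4-methoxyphenyl)methoxy]-4,8-dimethyldeca-3,7,9-trien-1-ol
Product: 22 (2R,3E,7Z)-2-[(4-methoxyphenyl)methoxy]-4,8-dimethyldeca-3,7,9-trienal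
Conditions: Dess–Martin periodinane, NaHCO3, CH2Cl2, 0 °C; used at once
Reagents that add atoms: none
Why: Dess–Martin oxidation under buffered, non-basic conditions, so that the α-alkoxy β,γ-unsaturated aldehyde is neither epimerised at C2 nor conjugated.

Step 12
Reactants: 22 (2R,3E,7Z)-2-[(4-methoxyphenyl)methoxy]-4,8-dimethyldeca-3,7,9-trienal
Product: 23 (3R,4E,8Z)-3-[(4-methoxyphenyl)methoxy]-5,9-dimethylundeca-4,8,10-trien-2-ol (both C2 epimers)
Conditions: MeMgBr, THF, −78 °C
Reagents that add atoms: methylmagnesium bromide, C[Mg]Br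
Why: Grignard addition brings in C14; fast addition at −78 °C outruns enolisation, and both carbinol epimers converge in the next step.

Step 13
Reactants: 23 (3R,4E,8Z)-3-[(4-methoxyphenyl)methoxy]-5,9-dimethylundeca-4,8,10-trien-2-ol
Product: 24 (3R,4E,8Z)-3-[(4-methoxyphenyl)methoxy]-5,9-dimethylundeca-4,8,10-trien-2-one
Conditions: Dess–Martin periodinane, NaHCO3, CH2Cl2, 0 °C → rt
Reagents that add atoms: none
Why: Dess–Martin oxidation of the secondary alcohol gives the methyl ketone without base, so C2 keeps its configuration.

Step 14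
Reactants: 24 (3R,4E,8Z)-3-[(4-methoxyphenyl)methoxy]-5,9-dimethylundeca-4,8,10-trien-2-one; 4 (E)-3-iodo-2-methylprop-2-enal
Product: 26 (1E,3R,6R,7E,11Z)-3-hydroxy-1-iodo-6-[(4-methoxyphenyl)methoxy]-2,8,12-trimethyltetradeca-1,7,11,13-tetraen-5-one, via boron enolate 25 (not isolated)
Conditions: (−)-Ipc2BCl, Et3N, Et2O, −78 → 0 °C; 4, −78 → −20 °C; then MeOH, pH 7 buffer, H2O2, 0 °C
Reagents that add atoms: none
Why: Diisopinocampheylboron-mediated aldol of a methyl ketone; the bulky chloroborane with Et3N enolises the methyl side only, and the chiral ligands are expected to direct the enolate to the Re face of the enal, which corresponds to 13R and forms C13–C14.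

Step 15
Reactants: 26 (1E,3R,6R,7E,11Z)-3-hydroxy-1-iodo-6-[(4-methoxyphenyl)methoxy]-2,8,12-trimethyltetradeca-1,7,11,13-tetraen-5-one
Product: 27 (1E,3R,6R,7E,11Z)-3-[(tert-butyldimethylsilyl)oxy]-1-iodo-6-[(4-methoxyphenyl)methoxy]-2,8,12-trimethyltetradeca-1,7,11,13-tetraen-5-one
Conditions: t-BuMe2SiOTf, 2,6-lutidine, CH2Cl2, −78 °C
Reagents that add atoms: tert-butyldimethylsilyl trifluoromethanesulfonate, CC(C)(C)[Si](C)(C)OS(=O)(=O)C(F)(F)F
Why: Silylation with the silyl triflate and a hindered base at −78 °C protects the β-hydroxy ketone without retro-aldol or elimination.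

Step 16
Reactants: 27 (1E,3R,6R,7E,11Z)-3-[(tert-butyldimethylsilyl)oxy]-1-iodo-6-[(4-methoxyphenyl)methoxy]-2,8,12-trimethyltetradeca-1,7,11,13-tetraen-5-one
Product: 28 2-{(2R,3E)-2-[(tert-butyldimethylsilyl)oxy]-4-iodo-3-methylbut-3-en-1-yl}-2-{(1R,2E,6Z)-1-[(4-methoxyphenyl)methoxy]-3,7-dimethylnona-2,6,8-trien-1-yl}-1,3-dioxolane
Conditions: Me3SiOCH2CH2OSiMe3, Me3SiOTf (cat.), CH2Cl2, −78 → −20 °C; pyridine quench
Reagents that add atoms: 1,2-bis(trimethylsilyloxy)ethane, C[Si](C)(C)OCCO[Si](C)(C)C
Why: Noyori ketalisation under aprotic conditions masks the C1 ketone; the absence of protic acid and the low temperature spare the β-silyloxy group, the p-methoxybenzyl ether and the Z diene.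

Step 17
Reactants: 28 2-{(2R,3E)-2-[(tert-butyldimethylsilyl)oxy]-4-iodo-3-methylbut-3-en-1-yl}-2-{(1R,2E,6Z)-1-[(4-methoxyphenyl)methoxy]-3,7-dimethylnona-2,6,8-trien-1-yl}-1,3-dioxolane
Product: 30 (6R,7E,11Z,15E,17R)-17-[(tert-butyldimethylsilyl)oxy]-6-[(4-methoxyphenyl)methoxy]-8,12,16-trimethyl-1,4-dioxaspiro[4.13]octadeca-7,11,15-triene, via alkylborane 29 (not isolated)
Conditions: 9-BBN (1.5 equiv), THF, 0 °C → rt; then added over 8 h to PdCl2(dppf)·CH2Cl2 (20 mol%), AsPh3 (20 mol%), Cs2CO3 (3 equiv), DMF/THF/H2O, 50 °C, final 1 mM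
Reagents that add atoms: none
Why: 9-BBN adds B–H syn across the monosubstituted C9=C10 end of the Z diene with boron on the terminal C10, giving a homoallylic (not allylic) borane, while the trisubstituted C3=C4 and C7=C8 olefins and the iodoalkene do not react with this bulky borane. Aqueous Cs2CO3 turns the B-alkyl-9-BBN into its hydroxyborate, zerovalent palladium formed from PdCl2(dppf) inserts into the C11–I bond with retention, the primary C10 alkyl group is transferred to palladium within the same molecule, and reductive elimination forms C10–C11. The closest known reaction type is the one-pot hydroboration and B-alkyl Suzuki–Miyaura macrocyclisation of an alkene-bearing alkenyl iodide. The 14-membered carbocycle is closed end to end through a 15-membered palladacycle, with slow addition keeping the borate dilute so that cyclisation outruns oligomerisation, helped by the three preformed olefins and the quaternary ketal carbon. No stereocentre is formed, and C2 and C13 are spectators. The step needs site-selective hydroboration (secured by the bulk of 9-BBN and the unique monosubstituted terminus), retention of E at C11=C12 (both organometallic steps at C11 are stereoretentive) and an untouched Z C7=C8 (the wide bite angle of dppf favours reductive elimination over β-hydride loss toward C9). C1 as dioxolane, C13 as silyl ether instead of an ionisable allylic ester, and C2 as ether keep every base- or palladium-labile site out of the reaction.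

Step 18
Reactants: 30 (6R,7E,11Z,15E,17R)-17-[(tert-butyldimethylsilyl)oxy]-6-[(4-methoxyphenyl)methoxy]-8,12,16-trimethyl-1,4-dioxaspiro[4.13]octadeca-7,11,15-triene
Product: 31 (6R,7E,11Z,15E,17R)-17-[(tert-butyldimethylsilyl)oxy]-8,12,16-trimethyl-1,4-dioxaspiro[4.13]octadeca-7,11,15-trien-6-ol
Conditions: DDQ, CH2Cl2/pH 7 phosphate buffer, 0 °C
Reagents that add atoms: none
Why: Oxidative cleavage of the p-methoxybenzyl ether by hydride abstraction at the electron-rich benzylic position; the buffer protects the ketal and the silyl ether, and the hindered allylic alcohol next to the quaternary ketal carbon is slow to over-oxidise.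

Step 19
Reactants: 31 (6R,7E,11Z,15E,17R)-17-[(tert-butyldimethylsilyl)oxy]-8,12,16-trimethyl-1,4-dioxaspiro[4.13]octadeca-7,11,15-trien-6-ol; 32 2-(diethoxyphosphoryl)propanoic acid
Product: 33 (6R,7E,11Z,15E,17R)-17-[(tert-butyldimethylsilyl)oxy]-8,12,16-trimethyl-1,4-dioxaspiro[4.13]octadeca-7,11,15-trien-6-yl 2-(diethoxyphosphoryl)propanoate (both epimers at the phosphonate carbon)
Conditions: dicyclohexylcarbodiimide, 4-(dimethylamino)pyridine (cat.), CH2Cl2, 0 °C → rt
Reagents that add atoms: none
Why: Steglich esterification forms the O–C16 bond; C2 is a plain carbinol next to a ketal at this stage and cannot epimerise.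

Step 20
Reactants: 33 (6R,7E,11Z,15E,17R)-17-[(tert-butyldimethylsilyl)oxy]-8,12,16-trimethyl-1,4-dioxaspiro[4.13]octadeca-7,11,15-trien-6-yl 2-(diethoxyphosphoryl)propanoate
Product: 34 (1R,2E,6Z,10E,12R)-12-[(tert-butyldimethylsilyl)oxy]-3,7,11-trimethyl-14-oxocyclotetradeca-2,6,10-trien-1-yl 2-(diethoxyphosphoryl)propanoate
Conditions: TsOH·H2O (cat.), acetone/H2O, rt
Reagents that add atoms: water, O
Why: Acid-catalysed ketal hydrolysis unmasks the C1 ketone; the hindered secondary silyl ether should outlast the dioxolane under catalytic acid, and the acylated C2 oxygen cannot take part in ketol shifts.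

Step 21
Reactants: 34 (1R,2E,6Z,10E,12R)-12-[(tert-butyldimethylsilyl)oxy]-3,7,11-trimethyl-14-oxocyclotetradeca-2,6,10-trien-1-yl 2-(diethoxyphosphoryl)propanoate
Product: 35 (2R,3E,7Z,11E,13R)-13-[(tert-butyldimethylsilyl)oxy]cembra-1(15),3,7,11-tetraen-16,2-olide
Conditions: LiCl, i-Pr2NEt, MeCN, rt
Reagents that add atoms: none
Why: Intramolecular Horner–Wadsworth–Emmons reaction under Masamune–Roush conditions closes the five-membered lactone at C1=C15; the lithium-chelated phosphonate is deprotonated by the amine, which is too weak to remove the C2 hydrogen or to eliminate the β-silyloxy group.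

Step 22
Reactants: 35 (2R,3E,7Z,11E,13R)-13-[(tert-butyldimethylsilyl)oxy]cembra-1(15),3,7,11-tetraen-16,2-olide
Product: 36 (2R,3E,7Z,11E,13R)-13-hydroxycembra-1(15),3,7,11-tetraen-16,2-olide
Conditions: HF·pyridine, pyridine, THF, 0 °C → rt
Reagents that add atoms: none
Why: Fluoride desilylation in a weakly acidic medium avoids the basic conditions that would epimerise C2 of the butenolide.

Step 23
Reactants: 36 (2R,3E,7Z,11E,13R)-13-hydroxycembra-1(15),3,7,11-tetraen-16,2-olide
Product: 37 (2R,3E,7Z,11E,13R)-13-acetoxycembra-1(15),3,7,11-tetraen-16,2-olide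
Conditions: Ac2O, pyridine, 4-(dimethylamino)pyridine (cat.), CH2Cl2, 0 °C
Reagents that add atoms: acetic anhydride, CC(=O)OC(C)=O
Why: Nucleophile-catalysed acylation of the secondary allylic alcohol with retention at C13; the acetate also deactivates C11=C12 toward the electrophilic oxidant of the last step.

Step 24
Reactants: 37 (2R,3E,7Z,11E,13R)-13-acetoxycembra-1(15),3,7,11-tetraen-16,2-olide
Product: 38 (2R,3E,7S,8R,11E,13R)-13-acetoxy-7,8-epoxycembra-1(15),3,11-trien-16,2-olide
Conditions: 1,2:4,5-di-O-isopropylidene-β-L-erythro-2,3-hexodiulo-2,6-pyranose (0.3 equiv), KHSO5 (as 2KHSO5·KHSO4·K2SO4), K2CO3, Bu4NHSO4, MeCN/CH2(OMe)2/aq. Na2B4O7–Na2EDTA, pH about 10, 0 °C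
Reagents that add atoms: potassium peroxymonosulfate, [K+].[O-]S(=O)(=O)OO
Why: Shi epoxidation; the chiral dioxirane transfers oxygen syn through a spiro transition state to the most electron-rich olefin, C7=C8, since C3=C4 and C11=C12 are deactivated by allylic oxygen and the butenolide olefin is electron-poor. With the single olefinic hydrogen in the hindered quadrant, the L-fructose-derived ketone is predicted to give S at C7, which with syn delivery to the Z olefin means 7S,8R.

## Compound list

1 | prop-2-yn-1-ol | C#CCO | starting material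
2 | dimethyl[(E)-3-(dimethylalumanyloxy)-2-methylprop-1-en-1-yl]alumane | C[Al](C)/C=C(\C)CO[Al](C)C | intermediate (not isolated)
3 | (E)-3-iodo-2-methylprop-2-en-1-ol | OC/C(C)=C/I | intermediate
4 | (E)-3-iodo-2-methylprop-2-enal | O=C/C(C)=C/I | intermediate
5 | (S)-2,2-dimethyl-1,3-dioxolane-4-carbaldehyde | O=C[C@@H]1COC(C)(C)O1 | starting material
6 | isopropenylmagnesium bromide | CC(=C)[Mg]Br | starting material
7 | 1-[(4S)-2,2-dimethyl-1,3-dioxolan-4-yl]-2-methylprop-2-en-1-ol (both carbinol epimers) | CC(=C)C(O)[C@@H]1COC(C)(C)O1 | intermediate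
8 | triethyl orthoacetate | CC(OCC)(OCC)OCC | starting material
9 | (4S)-4-{1-[(1-ethoxyethenyl)oxy]-2-methylprop-2-en-1-yl}-2,2-dimethyl-1,3-dioxolane | C=C(OCC)OC(C(C)=C)[C@@H]1COC(C)(C)O1 | intermediate (not isolated)
10 | ethyl (4E)-5-[(4R)-2,2-dimethyl-1,3-dioxolan-4-yl]-4-methylpent-4-enoate | CCOC(=O)CC/C(C)=C/[C@@H]1COC(C)(C)O1 | intermediate
11 | (4E)-5-[(4R)-2,2-dimethyl-1,3-dioxolan-4-yl]-4-methylpent-4-enal | O=CCC/C(C)=C/[C@@H]1COC(C)(C)O1 | intermediate
12 | ethyltriphenylphosphonium iodide | CC[P+](c1ccccc1)(c1ccccc1)c1ccccc1.[I-] | starting material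
13 | ethylidenetriphenylphosphorane | CC=P(c1ccccc1)(c1ccccc1)c1ccccc1 | intermediate (not isolated)
14 | (1-iodoethyl)triphenylphosphonium iodide | CC(I)[P+](c1ccccc1)(c1ccccc1)c1ccccc1.[I-] | intermediate (not isolated)
15 | (1-iodoethylidene)triphenylphosphorane | CC(I)=P(c1ccccc1)(c1ccccc1)c1ccccc1 | intermediate (not isolated)
16 | (4R)-4-[(1E,5Z)-6-iodo-2-methylhepta-1,5-dien-1-yl]-2,2-dimethyl-1,3-dioxolane | C/C(I)=C/CC/C(C)=C/[C@@H]1COC(C)(C)O1 | intermediate
17 | 4,4,5,5-tetramethyl-2-vinyl-1,3,2-dioxaborolane | C=CB1OC(C)(C)C(C)(C)O1 | starting material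
18 | (4R)-4-[(1E,5Z)-2,6-dimethylocta-1,5,7-trien-1-yl]-2,2-dimethyl-1,3-dioxolane | C=C/C(C)=C\CC/C(C)=C/[C@@H]1COC(C)(C)O1 | intermediate
19 | (2R,3E,7Z)-4,8-dimethyldeca-3,7,9-triene-1,2-diol | OC[C@H](O)/C=C(\C)CC/C=C(C)\C=C | intermediate
20 | (4R)-4-[(1E,5Z)-2,6-dimethylocta-1,5,7-trien-1-yl]-2-(4-methoxyphenyl)-1,3-dioxolane (both acetal epimers) | COc1ccc(cc1)C1OC[C@H](O1)/C=C(\C)CC/C=C(C)\C=C | intermediate
21 | (2R,3E,7Z)-2-[(4-methoxyphenyl)methoxy]-4,8-dimethyldeca-3,7,9-trien-1-ol | OC[C@H](OCc1ccc(OC)cc1)/C=C(\C)CC/C=C(C)\C=C | intermediate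
22 | (2R,3E,7Z)-2-[(4-methoxyphenyl)methoxy]-4,8-dimethyldeca-3,7,9-trienal | O=C[C@H](OCc1ccc(OC)cc1)/C=C(\C)CC/C=C(C)\C=C | intermediate
23 | (3R,4E,8Z)-3-[(4-methoxyphenyl)methoxy]-5,9-dimethylundeca-4,8,10-trien-2-ol (both C2 epimers) | CC(O)[C@H](OCc1ccc(OC)cc1)/C=C(\C)CC/C=C(C)\C=C | intermediate
24 | (3R,4E,8Z)-3-[(4-methoxyphenyl)methoxy]-5,9-dimethylundeca-4,8,10-trien-2-one | CC(=O)[C@H](OCc1ccc(OC)cc1)/C=C(\C)CC/C=C(C)\C=C | intermediate
25 | diisopinocampheylboron enolate of 24 (O-boryl enol ether at C1=C14, ligands from (+)-α-pinene) | C=C(OB([C@@H]1C[C@@H]2C[C@H]([C@H]1C)C2(C)C)[C@@H]1C[C@@H]2C[C@H]([C@H]1C)C2(C)C)[C@H](OCc1ccc(OC)cc1)/C=C(\C)CC/C=C(C)\C=C | intermediate (not isolated)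
26 | (1E,3R,6R,7E,11Z)-3-hydroxy-1-iodo-6-[(4-methoxyphenyl)methoxy]-2,8,12-trimethyltetradeca-1,7,11,13-tetraen-5-one | I/C=C(\C)[C@H](O)CC(=O)[C@H](OCc1ccc(OC)cc1)/C=C(\C)CC/C=C(C)\C=C | intermediate
27 | (1E,3R,6R,7E,11Z)-3-[(tert-butyldimethylsilyl)oxy]-1-iodo-6-[(4-methoxyphenyl)methoxy]-2,8,12-trimethyltetradeca-1,7,11,13-tetraen-5-one | I/C=C(\C)[C@H](O[Si](C)(C)C(C)(C)C)CC(=O)[C@H](OCc1ccc(OC)cc1)/C=C(\C)CC/C=C(C)\C=C | intermediate
28 | 2-{(2R,3E)-2-[(tert-butyldimethylsilyl)oxy]-4-iodo-3-methylbut-3-en-1-yl}-2-{(1R,2E,6Z)-1-[(4-methoxyphenyl)methoxy]-3,7-dimethylnona-2,6,8-trien-1-yl}-1,3-dioxolane | I/C=C(\C)[C@H](O[Si](C)(C)C(C)(C)C)CC1(OCCO1)[C@H](OCc2ccc(OC)cc2)/C=C(\C)CC/C=C(C)\C=C | intermediate (precursor of the key step)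
29 | B-alkyl-9-borabicyclo[3.3.1]nonane from 28 (boron on C10) | I/C=C(\C)[C@H](O[Si](C)(C)C(C)(C)C)CC1(OCCO1)[C@H](OCc2ccc(OC)cc2)/C=C(\C)CC/C=C(C)\CCB3C4CCCC3CCC4 | intermediate (not isolated)
30 | (6R,7E,11Z,15E,17R)-17-[(tert-butyldimethylsilyl)oxy]-6-[(4-methoxyphenyl)methoxy]-8,12,16-trimethyl-1,4-dioxaspiro[4.13]octadeca-7,11,15-triene | CC(C)(C)[Si](C)(C)O[C@@H]1CC2(OCCO2)[C@H](OCc3ccc(OC)cc3)/C=C(\C)CC/C=C(C)\CC/C=C/1C | intermediate (product of the key step)
31 | (6R,7E,11Z,15E,17R)-17-[(tert-butyldimethylsilyl)oxy]-8,12,16-trimethyl-1,4-dioxaspiro[4.13]octadeca-7,11,15-trien-6-ol | CC(C)(C)[Si](C)(C)O[C@@H]1CC2(OCCO2)[C@H](O)/C=C(\C)CC/C=C(C)\CC/C=C/1C | intermediate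
32 | 2-(diethoxyphosphoryl)propanoic acid | CCOP(=O)(OCC)C(C)C(=O)O | starting material
33 | (6R,7E,11Z,15E,17R)-17-[(tert-butyldimethylsilyl)oxy]-8,12,16-trimethyl-1,4-dioxaspiro[4.13]octadeca-7,11,15-trien-6-yl 2-(diethoxyphosphoryl)propanoate | CC(C)(C)[Si](C)(C)O[C@@H]1CC2(OCCO2)[C@H](OC(=O)C(C)P(=O)(OCC)OCC)/C=C(\C)CC/C=C(C)\CC/C=C/1C | intermediate
34 | (1R,2E,6Z,10E,12R)-12-[(tert-butyldimethylsilyl)oxy]-3,7,11-trimethyl-14-oxocyclotetradeca-2,6,10-trien-1-yl 2-(diethoxyphosphoryl)propanoate | CC(C)(C)[Si](C)(C)O[C@@H]1CC(=O)[C@H](OC(=O)C(C)P(=O)(OCC)OCC)/C=C(\C)CC/C=C(C)\CC/C=C/1C | intermediate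
35 | (2R,3E,7Z,11E,13R)-13-[(tert-butyldimethylsilyl)oxy]cembra-1(15),3,7,11-tetraen-16,2-olide | CC(C)(C)[Si](C)(C)O[C@@H]1CC2=C(C)C(=O)O[C@@H]2/C=C(\C)CC/C=C(C)\CC/C=C/1C | intermediate
36 | (2R,3E,7Z,11E,13R)-13-hydroxycembra-1(15),3,7,11-tetraen-16,2-olide | O[C@@H]1CC2=C(C)C(=O)O[C@@H]2/C=C(\C)CC/C=C(C)\CC/C=C/1C | intermediate
37 | (2R,3E,7Z,11E,13R)-13-acetoxycembra-1(15),3,7,11-tetraen-16,2-olide | CC(=O)O[C@@H]1CC2=C(C)C(=O)O[C@@H]2/C=C(\C)CC/C=C(C)\CC/C=C/1C | intermediate
38 | (2R,3E,7S,8R,11E,13R)-13-acetoxy-7,8-epoxycembra-1(15),3,11-trien-16,2-olide (CNP0302675.1) | CC(=O)O[C@@H]1CC2=C(C)C(=O)O[C@@H]2/C=C(\C)CC[C@@H]2O[C@]2(C)CC/C=C/1C | target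

## Step count and least certain steps

Total: 24 steps. Longest linear sequence: 22 steps (steps 3 to 24, from 5); steps 1 and 2 form a two-step side branch.

Step 17 (key step). The likely failures are bimolecular coupling to oligomers when the borate accumulates, protodeboronation, or β-hydride loss from the alkylpalladium intermediate before ring closure, all consequences of a slow transmetalation in a 15-membered transition state. Fallback: the same C10–C11 bond is made by a base-free intramolecular Negishi coupling. Setting out from 28, hydroboration as before (29) is followed by oxidation (NaBO3·4H2O) to the primary C10 alcohol F1. This is converted (I2, PPh3, imidazole) into the primary C10 iodide F2. Zinc insertion (Zn, LiCl, THF), which is much faster at a primary alkyl iodide than at the alkenyl iodide, gives the alkylzinc iodide F3. Slow addition of F3 to Pd(PPh3)4 in THF at 40 °C closes the ring, and the route is rejoined at 30.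

Step 14. The sense and level of facial control are the weakest stereochemical point: the reagent may give low selectivity or the wrong major epimer at C13 if the C2 alkoxy centre opposes it, and enolisation toward C2 would erode that centre. Fallback: C13 is set by ketone reduction instead. Setting out from 24, (c-C6H11)2BCl/Et3N gives the dicyclohexylboron enolate F4, which adds to 4 to give the C13-epimeric aldol mixture F5. Ketalisation (Me3SiOCH2CH2OSiMe3, Me3SiOTf) gives the O-trimethylsilyl hydroxy ketal F6, and K2CO3/MeOH frees the hydroxy ketal mixture F7. Dess–Martin oxidation gives the enone ketal F8. Corey–Bakshi–Shibata reduction with (S)-1-methyl-3,3-diphenyltetrahydro-1H,3H-pyrrolo[1,2-c][1,3,2]oxazaborole and catecholborane (toluene, −78 °C), in which the α-methyl alkenyl group acts as the large substituent, gives the (13R)-hydroxy ketal F9. Silylation (t-BuMe2SiOTf, 2,6-lutidine) rejoins the route at 28.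

Step 6. Olefination with the α-iodo ylide can give incomplete Z selectivity and loss of material through iodine-free or doubly iodinated ylide, because the reagent is generated in three successive in-flask operations. Fallback: setting out from 11, a Still–Gennari olefination (methyl 2-[bis(2,2,2-trifluoroethoxy)phosphoryl]propanoate, KN(SiMe3)2, 18-crown-6, THF, −78 °C) gives the Z enoate F10. Reduction (i-Bu2AlH) gives the Z allylic alcohol F11 and MnO2 gives the Z enal F12. Wittig methylenation (Ph3P=CH2) rejoins the route at 18.

Step 20 (and, for the same structural reason, step 16). The C1 carbonyl is flanked by an oxygen-bearing carbon, so both formation and hydrolysis of its ketal are slowed. Forcing the hydrolysis risks loss or β-elimination of the C13 silyl ether and acid-promoted isomerisation of the Z olefin. Fallback: C1 is carried as a silyl-protected carbinol instead of a ketal, which bypasses steps 16 and 20.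
- Setting out from 27, NaBH4 gives the C1 carbinol F13 (both epimers), and Et3SiOTf/2,6-lutidine gives the C1 triethylsilyl ether F14.
- The key step is applied unchanged: 9-BBN gives the C10 alkylborane F15, and the palladium coupling gives the macrocycle F16.
- DDQ gives the C2 alcohol F17, and esterification with 32 gives the phosphonate ester F18.
- Pyridinium p-toluenesulfonate in MeOH removes the triethylsilyl group selectively and gives the C1 alcohol F19. Dess–Martin oxidation rejoins the route at 34.

Step 24. Facial selectivity may be poor if the conformation of the macrocycle opposes the reagent, and the basic buffer may cause some acetate hydrolysis or epimerisation at C2; over-oxidation of a second olefin is a lesser risk. Fallback: the oxygen is delivered through a bromohydrin, which places it on the face opposite to the one attacked first by the electrophile and so complements direct epoxidation. Setting out from 37, N-bromosuccinimide in THF/H2O at 0 °C opens the bromonium ion at the tertiary C8 and gives the 7-bromo-8-hydroxy compound F20. Ag2O in THF closes the ring with inversion at C7, and the route is rejoined at 38.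

## Further compounds

F1 | step 17 | primary C10 alcohol from hydroboration–oxidation of 28 | I/C=C(\C)[C@H](O[Si](C)(C)C(C)(C)C)CC1(OCCO1)[C@H](OCc2ccc(OC)cc2)/C=C(\C)CC/C=C(C)\CCO
F2 | step 17 | primary C10 iodide corresponding to F1 | I/C=C(\C)[C@H](O[Si](C)(C)C(C)(C)C)CC1(OCCO1)[C@H](OCc2ccc(OC)cc2)/C=C(\C)CC/C=C(C)\CCI
F3 | step 17 | C10 alkylzinc iodide from F2 | I/C=C(\C)[C@H](O[Si](C)(C)C(C)(C)C)CC1(OCCO1)[C@H](OCc2ccc(OC)cc2)/C=C(\C)CC/C=C(C)\CC[Zn]I
F4 | step 14 | dicyclohexylboron enolate of 24 | C=C(OB(C1CCCCC1)C1CCCCC1)[C@H](OCc1ccc(OC)cc1)/C=C(\C)CC/C=C(C)\C=C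
F5 | step 14 | C13-epimeric mixture of aldol 26 | I/C=C(\C)C(O)CC(=O)[C@H](OCc1ccc(OC)cc1)/C=C(\C)CC/C=C(C)\C=C
F6 | step 14 | C13 O-trimethylsilyl C1 dioxolane (both C13 epimers) | I/C=C(\C)C(O[Si](C)(C)C)CC1(OCCO1)[C@H](OCc2ccc(OC)cc2)/C=C(\C)CC/C=C(C)\C=C
F7 | step 14 | C13 hydroxy C1 dioxolane (both C13 epimers) | I/C=C(\C)C(O)CC1(OCCO1)[C@H](OCc2ccc(OC)cc2)/C=C(\C)CC/C=C(C)\C=C
F8 | step 14 | C13 enone C1 dioxolane | I/C=C(\C)C(=O)CC1(OCCO1)[C@H](OCc2ccc(OC)cc2)/C=C(\C)CC/C=C(C)\C=C
F9 | step 14 | (13R)-hydroxy C1 dioxolane (desilyl 28) | I/C=C(\C)[C@H](O)CC1(OCCO1)[C@H](OCc2ccc(OC)cc2)/C=C(\C)CC/C=C(C)\C=C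
F10 | step 6 | methyl (2Z,6E)-7-[(4R)-2,2-dimethyl-1,3-dioxolan-4-yl]-2,6-dimethylhepta-2,6-dienoate | COC(=O)/C(C)=C\CC/C(C)=C/[C@@H]1COC(C)(C)O1
F11 | step 6 | (2Z,6E)-7-[(4R)-2,2-dimethyl-1,3-dioxolan-4-yl]-2,6-dimethylhepta-2,6-dien-1-ol | OC/C(C)=C\CC/C(C)=C/[C@@H]1COC(C)(C)O1
F12 | step 6 | (2Z,6E)-7-[(4R)-2,2-dimethyl-1,3-dioxolan-4-yl]-2,6-dimethylhepta-2,6-dienal | O=C/C(C)=C\CC/C(C)=C/[C@@H]1COC(C)(C)O1
F13 | step 20 | C1 carbinol from reduction of 27 (both C1 epimers) | I/C=C(\C)[C@H](O[Si](C)(C)C(C)(C)C)CC(O)[C@H](OCc1ccc(OC)cc1)/C=C(\C)CC/C=C(C)\C=C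
F14 | step 20 | C1 triethylsilyl ether of F13 | I/C=C(\C)[C@H](O[Si](C)(C)C(C)(C)C)CC(O[Si](CC)(CC)CC)[C@H](OCc1ccc(OC)cc1)/C=C(\C)CC/C=C(C)\C=C
F15 | step 20 | C10 B-alkyl-9-borabicyclo[3.3.1]nonane from F14 | I/C=C(\C)[C@H](O[Si](C)(C)C(C)(C)C)CC(O[Si](CC)(CC)CC)[C@H](OCc1ccc(OC)cc1)/C=C(\C)CC/C=C(C)\CCB1C2CCCC1CCC2
F16 | step 20 | 14-membered triene with C13 tert-butyldimethylsilyl ether, C1 triethylsilyl ether and C2 p-methoxybenzyl ether | CC(C)(C)[Si](C)(C)O[C@@H]1CC(O[Si](CC)(CC)CC)[C@H](OCc2ccc(OC)cc2)/C=C(\C)CC/C=C(C)\CC/C=C/1C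
F17 | step 20 | C2 alcohol from F16 | CC(C)(C)[Si](C)(C)O[C@@H]1CC(O[Si](CC)(CC)CC)[C@H](O)/C=C(\C)CC/C=C(C)\CC/C=C/1C
F18 | step 20 | C2 2-(diethoxyphosphoryl)propanoate of F17 | CC(C)(C)[Si](C)(C)O[C@@H]1CC(O[Si](CC)(CC)CC)[C@H](OC(=O)C(C)P(=O)(OCC)OCC)/C=C(\C)CC/C=C(C)\CC/C=C/1C
F19 | step 20 | C1 alcohol from F18 | CC(C)(C)[Si](C)(C)O[C@@H]1CC(O)[C@H](OC(=O)C(C)P(=O)(OCC)OCC)/C=C(\C)CC/C=C(C)\CC/C=C/1C
F20 | step 24 | (2R,3E,7R,8R,11E,13R)-13-acetoxy-7-bromo-8-hydroxycembra-1(15),3,11-trien-16,2-olide | CC(=O)O[C@@H]1CC2=C(C)C(=O)O[C@@H]2/C=C(\C)CC[C@@H](Br)[C@](C)(O)CC/C=C/1C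
A1 | alternative 1 | (2E,6E,10E)-2,6,10-trimethyl-11-[(2R,4R)-4-methyl-3-methylidene-5-oxooxolan-2-yl]undeca-2,6,10-trienal | C=C1[C@@H](C)C(=O)O[C@@H]1/C=C(\C)CC/C=C(\C)CC/C=C(C)/C=O
A2 | alternative 1 | (2R,3E,7E,11E,13R)-13-hydroxycembra-1(15),3,7,11-tetraen-16,2-olide | O[C@@H]1CC2=C(C)C(=O)O[C@@H]2/C=C(\C)CC/C=C(\C)CC/C=C/1C
A3 | alternative 2 | 17-membered cyclic ether C2–O–C16 with C3≡C4, (E)-C1=C15, (7S,8R)-oxirane, (11E)-olefin and (13R) silyl ether | CC(C)(C)[Si](C)(C)O[C@@H]1C/C=C(\C)COCC#CCC[C@@H]2O[C@]2(C)CC/C=C/1C
A4 | alternative 2 | 14-membered cycloalkyne with C2 propargylic alcohol and C1 isopropenyl group | CC(C)(C)[Si](C)(C)O[C@@H]1C[C@@H](C(C)=C)[C@H](O)C#CCC[C@@H]2O[C@]2(C)CC/C=C/1C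
A5 | alternative 3 | open-chain butenolide epoxide with methyl-capped alkynes at C11 and C12 and C13 silyl ether | CC#C[C@H](O[Si](C)(C)C(C)(C)C)CC1=C(C)C(=O)O[C@@H]1/C=C(\C)CC[C@@H]2O[C@]2(C)CCC#CC
A6 | alternative 3 | 14-membered cycloalkyne (C11≡C12) with butenolide, epoxide and C13 silyl ether | CC(C)(C)[Si](C)(C)O[C@@H]1CC2=C(C)C(=O)O[C@@H]2/C=C(\C)CC[C@@H]2O[C@]2(C)CCC#C1
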